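Ring positions are given in flavone numbering (O1, C2, C3, C4, C4a, C5 to C8, C8a; ring B primed) throughout, also for open-chain precursors.

## Analysis of the target

Compound 15 is a flavonol: a 4H-chromen-4-one (ring A fused to the pyranone ring C) with a 3,4-dihydroxyphenyl ring B on C2 and a hydroxyl on C3. Ring A carries oxygen on C5, C7 and C8, so C6 is its only CH. There is no stereocentre; the difficulty is regiochemical, namely to tell six phenolic or enolic oxygens apart: O7 is a methyl ether, O8 carries the acetyl group, and O3, O5, O3′ and O4′ are free. The aryl acetate on O8 is the most fragile group, since bases and nucleophiles cleave or move it, so it must go on late and everything after it must be neutral. The catechol and the 5,8-dioxygenated ring A are easily oxidised, and a 5,7,8-trioxygenated flavone with a free 5-hydroxyl can isomerise to the 5,6,7-pattern in hot strong acid (Wessely–Moser rearrangement), which excludes harsh acidic dealkylation at the end. The plan rests on the fact that O5 and O8 stand para on ring A, so ring A is the reduced form of a 1,4-benzoquinone with carbonyl groups at C5 and C8. In that quinone C8a is the β-carbon of the C5 enone, so the O1–C8a bond is a vinylogous ester bond that can be made by exchange of a methoxy group. After reduction, the hydrogen bond from the 5-hydroxyl to the C4 carbonyl separates O5 from O8.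

## Retrosynthetic reasoning

**15 from 14.** The last bonds cut are the three benzyl–oxygen bonds at O3, O3′ and O4′. Hydrogenolysis is neutral, leaves the aryl acetate and the methyl ether alone, and needs no acid that could start a Wessely–Moser isomerisation. Compound 14 therefore carries the full substitution pattern of 15 with three benzyl ethers.

**14 from 13.** The acetyl–O8 bond is cut next. In 13 only O5 and O8 are free, and the 5-hydroxyl is held by the C4 carbonyl, so the acylation has to distinguish only these two and the chelation does that.

**13 from 12.** Compound 13 is a para-hydroquinone and goes back to the flavone-5,8-quinone 12 by a two-electron reduction. This turns the para relationship of O5 and O8 into a handle: in 12 both positions are carbonyl groups and O7 alone is an ether.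

**12 from 10 (key disconnection).** In 12 the O1–C8a bond is cut. The open form is the acylquinone 10, in which C8a carries a methoxy group and the side chain on C4a is a 1,3-diketone with the benzyloxy group on its central carbon, the future C3. Cutting here, and not at O1–C2 or C4–C4a, keeps C2, C3 and C4 in one side chain at their final oxidation level and needs no free phenol on ring A, hence no selective dealkylation. In the forward direction the enol oxygen on the aroyl carbon must add to C8a and the methoxy group must leave, through adduct 11.

**10 from 9.** The two quinone carbonyl groups go back to methyl ethers, which gives the tetramethoxyphenyl diketone 9. Its ring has only one pair of para methoxy groups, those on the future C5 and C8. Oxidative demethylation can therefore give only the 1,4-quinone 10 and leaves the methoxy groups on the future C7 and C8a.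

**9 from 8, and 8 from 5 and 6.** The diketone is cut at C2–C3. Direct C-aroylation of the enolate of 5 would compete with O-acylation. Aldol addition of enolate 7 to aldehyde 6, followed by oxidation of the carbinol of 8, makes the same bond without that ambiguity and in the same number of steps. The stereocentres of 8 are erased later and need no control.

**5 from 3 and 2.** Ketone 5 is cut at C4–C4a. Arene 3 is symmetrical and each of its two equivalent CH positions lies between two methoxy groups, so deprotonation gives a single aryllithium 4, which is acylated by the Weinreb amide 2. A Friedel–Crafts acylation of 3 with 1 would make this bond in one step. It was set aside because an alkoxyacetyl chloride tends to decarbonylate under Lewis acids, and the Lewis acid would also threaten the benzyl ether and the methoxy group ortho to the new carbonyl.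

**2 from 1.** Amide 2 comes from the commercial acid chloride 1 by N-acylation.

## Alternatives that were turned down

**Alternative 1:** Ring C closed by ester olefination, cut at C2=C3.
- Forward key step: the aryl ester 3-(benzyloxy)-5-methoxy-6-(methoxymethoxy)-2-[(triphenylphosphoranylidene)acetyl]phenyl 3,4-bis(benzyloxy)benzoate A2 is heated. The ylide carbon attacks the neighbouring ester carbonyl, the phosphorus leaves as its oxide, and the flavone 5-(benzyloxy)-2-[3,4-bis(benzyloxy)phenyl]-7-methoxy-8-(methoxymethoxy)-4H-chromen-4-one A1 results.
- For it: this ring closure is an established route to chromones and runs under neutral conditions. In A1 each ring A oxygen has its own group (benzyl on O5, methyl on O7, methoxymethyl on O8), so acetylation of O8 would be unambiguous. On precedent for the ring closure and on the differentiation of O8 it is stronger than the quinone route.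
- Against it: A1 has hydrogen on C3, so the 3-hydroxyl must be introduced afterwards by oxidation of an electron-rich flavone. A2 needs a pentasubstituted ring A with four different oxygen substituents, built by stepwise protection and oxidation before the ylide is made.
- Comparison: the chosen route is shorter, brings O3 in with the side chain, and takes ring A from the symmetrical arene 3, differentiating O5, O7 and O8 by the quinone redox pair and by chelation. The price is a less tested ring closure and a selective acetylation.

**Alternative 2:** Propargyl ether Claisen cascade, cut at C4–C4a.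
- Forward key step: the ether 4-{1-[5-(benzyloxy)-3-methoxy-2-(methoxymethoxy)phenoxy]prop-2-yn-1-yl}-1,2-bis(benzyloxy)benzene A4 is heated. Claisen rearrangement to the only free ortho position, hydrogen shift and oxa-6π electrocyclisation give racemic 5-(benzyloxy)-2-[3,4-bis(benzyloxy)phenyl]-7-methoxy-8-(methoxymethoxy)-2H-chromene A3.
- For it: the step is purely thermal, its regiochemistry is fixed by the blocked second ortho position, and the oxygens are differentiated as in Alternative 1. In mildness of the ring-forming step it is at least as good as the chosen route.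
- Against it: A3 is a flavene. C4 and C3 are CH and C2 is sp3, so three atoms of ring C are at the wrong oxidation level. The sequel would oxidise C4 to the ketone, dehydrogenate C2 and hydroxylate C3 on an acid-sensitive, electron-rich chromene. The C2 stereocentre is made only to be destroyed. The ether carbon of A4 is both benzylic and propargylic with a donor aryl group, so it ionises easily when A4 is made and when it is heated.
- Comparison: the chosen route sets C2, C3 and C4 at their final oxidation level in the ring-closing step and needs no oxidation of the heterocycle afterwards.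

**Alternative 3:** Aryne insertion into an arylpropiolic acid, cutting O1–C8a, C4–C4a and O1–C2 at once.
- Forward key step: the aryne released by fluoride from 3,5-dimethoxy-2-(trimethylsilyl)phenyl trifluoromethanesulfonate A7 inserts into the C–O bond of 3-[3,4-bis(benzyloxy)phenyl]prop-2-ynoic acid A6. The resulting phenoxide adds to the ynone and gives 2-[3,4-bis(benzyloxy)phenyl]-5,7-dimethoxy-4H-chromen-4-one A5.
- For it: three bonds form in one operation from two simple components. For the bare flavone core it is clearly the strongest in convergence and step economy.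
- Against it: A5 has no oxygen on C8 and none on C3, and O5 and O7 are both methyl ethers. Reaching 15 would need selective 5-O-demethylation, hydroxylation of C8 para to the 5-hydroxyl (Elbs-type persulfate oxidation, which is inherently inefficient on polyphenols), hydroxylation of C3, and then differentiation of O8 from four other hydroxyls. The regiochemistry of the insertion rests only on the inductive effect of the methoxy group next to the aryne bond.
- Comparison: the chosen route gives up the convergent core assembly but has all six oxygens in place before ring closure and needs no C–H oxidation afterwards.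

Key step: step 6

## Route

Remark on the chemistry: compound 8 is carried forward as a mixture of diastereomers, because both of its stereocentres become trigonal again in steps 4 and 6.

Step 1
Reactants: 1 benzyloxyacetyl chloride
Product: 2 2-(benzyloxy)-N-methoxy-N-methylacetamide
Conditions: MeNHOMe·HCl, Et3N, CH2Cl2, 0 °C to rt
Reagents that add atoms: N,O-dimethylhydroxylamine hydrochloride, CNOC.Cl
Why: N-Acylation of the hydroxylamine by the acid chloride gives the Weinreb amide, which is needed so that the aryllithium of step 2 adds only once.

Step 2
Reactants: 3 1,2,3,5-tetramethoxybenzene; 2 2-(benzyloxy)-N-methoxy-N-methylacetamide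
Product: 5 2-(benzyloxy)-1-(2,3,4,6-tetramethoxyphenyl)ethan-1-one, via (2,3,4,6-tetramethoxyphenyl)lithium 4 (not isolated)
Conditions: n-BuLi, THF, 0 °C to rt; then 2, −78 to 0 °C; 1 M HCl
Reagents that add atoms: none
Why: Directed ortho-lithiation removes one of the two equivalent ring hydrogens, each flanked by two methoxy groups, and the aryllithium adds to the amide (Weinreb ketone synthesis). The chelated tetrahedral adduct should persist until work-up, so no tertiary alcohol forms, and no Lewis acid is present that could cleave the benzyl or ortho-methyl ethers.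

Step 3
Reactants: 5 2-(benzyloxy)-1-(2,3,4,6-tetramethoxyphenyl)ethan-1-one; 6 3,4-bis(benzyloxy)benzaldehyde
Product: 8 2-(benzyloxy)-3-[3,4-bis(benzyloxy)phenyl]-3-hydroxy-1-(2,3,4,6-tetramethoxyphenyl)propan-1-one (racemic syn/anti mixture), via lithium 2-(benzyloxy)-1-(2,3,4,6-tetramethoxyphenyl)ethen-1-olate 7 (not isolated)
Conditions: LiN(SiMe3)2, THF, −78 °C; then 6, −78 °C; AcOH, −78 °C
Reagents that add atoms: none
Why: Aldol addition of the lithium enolate to the non-enolisable aldehyde forms the C2–C3 bond, and the cold acidic quench should prevent retro-aldol cleavage. The two new stereocentres are deliberately not controlled, since step 4 removes the carbinol centre and step 6 the other.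

Step 4
Reactants: 8 2-(benzyloxy)-3-[3,4-bis(benzyloxy)phenyl]-3-hydroxy-1-(2,3,4,6-tetramethoxyphenyl)propan-1-one
Product: 9 2-(benzyloxy)-1-[3,4-bis(benzyloxy)phenyl]-3-(2,3,4,6-tetramethoxyphenyl)propane-1,3-dione
Conditions: Dess–Martin periodinane, CH2Cl2, 0 °C to rt
Reagents that add atoms: none
Why: Dess–Martin oxidation of the secondary benzylic alcohol gives the 1,3-diketone from both diastereomers; the medium is non-basic, so retro-aldol cleavage is not expected, and benzyl and methyl ethers are inert.

Step 5
Reactants: 9 2-(benzyloxy)-1-[3,4-bis(benzyloxy)phenyl]-3-(2,3,4,6-tetramethoxyphenyl)propane-1,3-dione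
Product: 10 2-{2-(benzyloxy)-3-[3,4-bis(benzyloxy)phenyl]-3-oxopropanoyl}-3,5-dimethoxy-1,4-benzoquinone
Conditions: (NH4)2Ce(NO3)6, MeCN–H2O, 0 °C, short reaction time
Reagents that add atoms: water, O
Why: Oxidative demethylation of a para-dimethoxyarene by tetravalent cerium: the arene radical cation is attacked by water at the two para methoxy-bearing carbons and methanol is lost. The ring has only one para pair of methoxy groups, so only the 1,4-quinone with methoxy groups left on C7 and C8a can form. The acyl-deactivated ring B and the α-substituted, weakly enolised diketone should react more slowly than the tetraalkoxyarene.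

Step 6
Reactants: 10 2-{2-(benzyloxy)-3-[3,4-bis(benzyloxy)phenyl]-3-oxopropanoyl}-3,5-dimethoxy-1,4-benzoquinone
Product: 12 3-(benzyloxy)-2-[3,4-bis(benzyloxy)phenyl]-7-methoxy-4H-chromene-4,5,8-trione, via potassium enolate of the C8a adduct 11 (not isolated)
Conditions: K2CO3, MeCN, 0 °C to rt, Ar
Reagents that add atoms: none
Why: K2CO3 deprotonates the 1,3-diketone of 10, and the enolate oxygen on the aroyl carbon (the future O1) adds to C8a, the β-carbon of both the ring enone C5(=O)–C4a=C8a and the side-chain C4 ketone, to give the tetrahedral adduct 11. Adduct 11 then expels the C8a methoxy group as methoxide and the quinone is restored as part of ring C, an addition–elimination (nucleophilic vinylic substitution). The closest known reaction type is the vinylogous ester exchange of methoxy-1,4-benzoquinones and of alkoxymethylene 1,3-dicarbonyl compounds with oxygen and nitrogen nucleophiles, run here intramolecularly. Ring C closes in the 6-endo-trig mode, because the attacked C4a=C8a bond lies inside the new ring, and the product gains the conjugation of a 4-pyranone. No stereocentre is formed, since the sp3 centre at C8a of 11 is lost again. The step needs site selectivity between the two methoxy groups and O- rather than C-attack of the ambident enolate. Only C8a is reachable through a six-membered transition state and only it is activated by two carbonyl groups, so the C7 methoxy group stays, and attack through the central carbon would need a four-membered ring. The released methoxide is taken up as methanol by KHCO3, which should keep C6 and C7 of 12 free from conjugate addition.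

Step 7
Reactants: 12 3-(benzyloxy)-2-[3,4-bis(benzyloxy)phenyl]-7-methoxy-4H-chromene-4,5,8-trione
Product: 13 3-(benzyloxy)-2-[3,4-bis(benzyloxy)phenyl]-5,8-dihydroxy-7-methoxy-4H-chromen-4-one
Conditions: Na2S2O4, EtOAc–H2O, rt, Ar
Reagents that add atoms: none
Why: Dithionite reduction of the quinone to the hydroquinone, which is aromatic and so favoured; the pyranone, the benzyl ethers and the methyl ether are not reduced. The air-sensitive product is used directly.

Step 8
Reactants: 13 3-(benzyloxy)-2-[3,4-bis(benzyloxy)phenyl]-5,8-dihydroxy-7-methoxy-4H-chromen-4-one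
Product: 14 3-(benzyloxy)-2-[3,4-bis(benzyloxy)phenyl]-5-hydroxy-7-methoxy-4-oxo-4H-chromen-8-yl acetate
Conditions: Ac2O (1.05 equiv), pyridine, CH2Cl2, 0 °C, Ar
Reagents that add atoms: acetic anhydride, CC(=O)OC(C)=O
Why: Chemoselective O-acetylation: the 5-hydroxyl is hydrogen-bonded to the C4 carbonyl and is a poor nucleophile, so a near-stoichiometric amount of anhydride at low temperature should acylate only O8.

Step 9
Reactants: 14 3-(benzyloxy)-2-[3,4-bis(benzyloxy)phenyl]-5-hydroxy-7-methoxy-4-oxo-4H-chromen-8-yl acetate
Product: 15 2-(3,4-dihydroxyphenyl)-3,5-dihydroxy-7-methoxy-4-oxo-4H-chromen-8-yl acetate (gossypetin 7-methyl ether 8-acetate)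
Conditions: H2 (1 atm), Pd/C, EtOAc–THF, rt
Reagents that add atoms: none
Why: Hydrogenolysis of the three benzyl ethers under neutral, non-nucleophilic conditions; the aryl acetate, the methyl ether and the tetrasubstituted C2=C3 bond should survive. No alcohol solvent is used, so the acetate is not transesterified, and O8 has no free neighbouring hydroxyl to which the acetyl group could migrate.

## Compound list

1 | benzyloxyacetyl chloride | O=C(Cl)COCc1ccccc1 | starting material
2 | 2-(benzyloxy)-N-methoxy-N-methylacetamide | CON(C)C(=O)COCc1ccccc1 | intermediate
3 | 1,2,3,5-tetramethoxybenzene | COc1cc(OC)c(OC)c(OC)c1 | starting material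
4 | (2,3,4,6-tetramethoxyphenyl)lithium | [Li]c1c(OC)cc(OC)c(OC)c1OC | intermediate
5 | 2-(benzyloxy)-1-(2,3,4,6-tetramethoxyphenyl)ethan-1-one | COc1cc(OC)c(C(=O)COCc2ccccc2)c(OC)c1OC | intermediate
6 | 3,4-bis(benzyloxy)benzaldehyde | O=Cc1ccc(OCc2ccccc2)c(OCc2ccccc2)c1 | starting material
7 | lithium 2-(benzyloxy)-1-(2,3,4,6-tetramethoxyphenyl)ethen-1-olate (drawn as the chelated Z-enolate) | [Li]O/C(=C\OCc1ccccc1)c1c(OC)cc(OC)c(OC)c1OC | intermediate
8 | 2-(benzyloxy)-3-[3,4-bis(benzyloxy)phenyl]-3-hydroxy-1-(2,3,4,6-tetramethoxyphenyl)propan-1-one (racemic syn/anti mixture) | COc1cc(OC)c(C(=O)C(OCc2ccccc2)C(O)c2ccc(OCc3ccccc3)c(OCc3ccccc3)c2)c(OC)c1OC | intermediate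
9 | 2-(benzyloxy)-1-[3,4-bis(benzyloxy)phenyl]-3-(2,3,4,6-tetramethoxyphenyl)propane-1,3-dione | COc1cc(OC)c(C(=O)C(OCc2ccccc2)C(=O)c2ccc(OCc3ccccc3)c(OCc3ccccc3)c2)c(OC)c1OC | intermediate
10 | 2-{2-(benzyloxy)-3-[3,4-bis(benzyloxy)phenyl]-3-oxopropanoyl}-3,5-dimethoxy-1,4-benzoquinone | COC1=CC(=O)C(C(=O)C(OCc2ccccc2)C(=O)c2ccc(OCc3ccccc3)c(OCc3ccccc3)c2)=C(OC)C1=O | intermediate
11 | potassium 3-(benzyloxy)-2-[3,4-bis(benzyloxy)phenyl]-7,8a-dimethoxy-4,8-dioxo-8,8a-dihydro-4H-chromen-5-olate (racemic) | [K+].[O-]C1=C2C(=O)C(OCc3ccccc3)=C(c3ccc(OCc4ccccc4)c(OCc4ccccc4)c3)OC2(OC)C(=O)C(OC)=C1 | intermediate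
12 | 3-(benzyloxy)-2-[3,4-bis(benzyloxy)phenyl]-7-methoxy-4H-chromene-4,5,8-trione | COC1=CC(=O)C2=C(OC(c3ccc(OCc4ccccc4)c(OCc4ccccc4)c3)=C(OCc3ccccc3)C2=O)C1=O | intermediate
13 | 3-(benzyloxy)-2-[3,4-bis(benzyloxy)phenyl]-5,8-dihydroxy-7-methoxy-4H-chromen-4-one | COc1cc(O)c2c(=O)c(OCc3ccccc3)c(-c3ccc(OCc4ccccc4)c(OCc4ccccc4)c3)oc2c1O | intermediate
14 | 3-(benzyloxy)-2-[3,4-bis(benzyloxy)phenyl]-5-hydroxy-7-methoxy-4-oxo-4H-chromen-8-yl acetate | COc1cc(O)c2c(=O)c(OCc3ccccc3)c(-c3ccc(OCc4ccccc4)c(OCc4ccccc4)c3)oc2c1OC(C)=O | intermediate
15 | 2-(3,4-dihydroxyphenyl)-3,5-dihydroxy-7-methoxy-4-oxo-4H-chromen-8-yl acetate (gossypetin 7-methyl ether 8-acetate) | COc1cc(O)c2c(=O)c(O)c(-c3ccc(O)c(O)c3)oc2c1OC(C)=O | target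

## Step count and least certain steps

Total step count: 9. Longest linear sequence: 9 steps (1 → 2 → 5 → 8 → 9 → 10 → 12 → 13 → 14 → 15); 3 and 6 are bought.

**Step 6 (key step).** The likeliest failure is electron transfer from the enolate to the strongly accepting acylquinone, leading to redox decomposition or radical coupling instead of polar addition. Attack of the released methoxide or of adventitious water at C8a or C6 before ring closure is the second risk. The fallback sets out from 9 and returns at 12; it closes ring C on a phenol and makes the quinone afterwards. Chelation-controlled cleavage of the methyl ether on the future C8a of 9 with MgI2·OEt2 should give 2-(benzyloxy)-1-[3,4-bis(benzyloxy)phenyl]-3-(2-hydroxy-3,4,6-trimethoxyphenyl)propane-1,3-dione F1. The methoxy group cleaved is expected to be the one flanked by the carbonyl and by a second methoxy group, as is usual in such ketones. Acid-catalysed cyclodehydration (TsOH, toluene, heat) should then give 3-(benzyloxy)-2-[3,4-bis(benzyloxy)phenyl]-5,7,8-trimethoxy-4H-chromen-4-one F2. With O5 still methylated no Wessely–Moser isomerisation is possible. Oxidative demethylation of the para 5,8-dimethoxy pair of F2 with (NH4)2Ce(NO3)6 in MeCN–H2O should deliver 12.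

**Step 5.** The likeliest failure is one-electron oxidation of the diketone enol by tetravalent cerium in competition with oxidation of the arene. Hydrolysis of the doubly activated C8a methoxy group of 10 in the aqueous acidic medium is the second risk. The fallback sets out from 8 and returns at 10; it swaps the two oxidations so that no 1,3-diketone meets the cerium reagent. Treatment of 8 with (NH4)2Ce(NO3)6 in MeCN–H2O at 0 °C should give 2-{2-(benzyloxy)-3-[3,4-bis(benzyloxy)phenyl]-3-hydroxypropanoyl}-3,5-dimethoxy-1,4-benzoquinone F3. Dess–Martin oxidation of its carbinol, which the quinone tolerates, then gives 10.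

**Step 8.** The likeliest failures are loss of selectivity, with O5 acetylated as well, and re-oxidation of the hydroquinone 13 to 12 by traces of air in the basic medium. The fallback sets out from 13 and returns at 14; it protects O5 instead of relying on rate differences. B(OAc)3, made from B(OH)3 and Ac2O, in Ac2O binds the 5-oxygen and the C4 carbonyl oxygen in a six-membered chelate while O8 is acetylated. This gives the diacetoxyboron chelate of 3-(benzyloxy)-2-[3,4-bis(benzyloxy)phenyl]-5-hydroxy-7-methoxy-4-oxo-4H-chromen-8-yl acetate F4. Stirring F4 with water at rt hydrolyses the chelate to 14. The acidic medium also protects the hydroquinone from air oxidation.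

**Step 9.** The likeliest failure is slow cleavage of the 3-O-benzyl ether, which is flanked by ring B and the carbonyl. Long exposure could then cost the acetate or partly saturate C2=C3. The fallback sets out from 14 and returns at 15; it replaces reductive cleavage by Lewis-acid cleavage. BCl3 with pentamethylbenzene as benzyl cation trap in CH2Cl2 at −78 °C should remove the three benzyl groups and leave the aryl acetate and the 7-methyl ether, which is not ortho to a carbonyl. This fallback makes no new compound (F0).

## Further compounds

F1 | step 6 | 2-(benzyloxy)-1-[3,4-bis(benzyloxy)phenyl]-3-(2-hydroxy-3,4,6-trimethoxyphenyl)propane-1,3-dione | COc1cc(OC)c(C(=O)C(OCc2ccccc2)C(=O)c2ccc(OCc3ccccc3)c(OCc3ccccc3)c2)c(O)c1OC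
F2 | step 6 | 3-(benzyloxy)-2-[3,4-bis(benzyloxy)phenyl]-5,7,8-trimethoxy-4H-chromen-4-one | COc1cc(OC)c2c(=O)c(OCc3ccccc3)c(-c3ccc(OCc4ccccc4)c(OCc4ccccc4)c3)oc2c1OC
F3 | step 5 | 2-{2-(benzyloxy)-3-[3,4-bis(benzyloxy)phenyl]-3-hydroxypropanoyl}-3,5-dimethoxy-1,4-benzoquinone (racemic diastereomer mixture) | COC1=CC(=O)C(C(=O)C(OCc2ccccc2)C(O)c2ccc(OCc3ccccc3)c(OCc3ccccc3)c2)=C(OC)C1=O
F4 | step 8 | diacetoxyboron chelate (O5, O4) of 3-(benzyloxy)-2-[3,4-bis(benzyloxy)phenyl]-5-hydroxy-7-methoxy-4-oxo-4H-chromen-8-yl acetate | CC(=O)O[B-]1(OC(C)=O)Oc2cc(OC)c(OC(C)=O)c3[o+]c(-c4ccc(OCc5ccccc5)c(OCc5ccccc5)c4)c(OCc4ccccc4)c(O1)c23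
F0 | step 9 | none | none
A1 | alternative 1 | 5-(benzyloxy)-2-[3,4-bis(benzyloxy)phenyl]-7-methoxy-8-(methoxymethoxy)-4H-chromen-4-one | COCOc1c(OC)cc(OCc2ccccc2)c2c(=O)cc(-c3ccc(OCc4ccccc4)c(OCc4ccccc4)c3)oc12
A2 | alternative 1 | 3-(benzyloxy)-5-methoxy-6-(methoxymethoxy)-2-[(triphenylphosphoranylidene)acetyl]phenyl 3,4-bis(benzyloxy)benzoate | COCOc1c(OC)cc(OCc2ccccc2)c(C(=O)C=P(c2ccccc2)(c2ccccc2)c2ccccc2)c1OC(=O)c1ccc(OCc2ccccc2)c(OCc2ccccc2)c1
A3 | alternative 2 | 5-(benzyloxy)-2-[3,4-bis(benzyloxy)phenyl]-7-methoxy-8-(methoxymethoxy)-2H-chromene (racemic) | COCOc1c(OC)cc(OCc2ccccc2)c2C=CC(c3ccc(OCc4ccccc4)c(OCc4ccccc4)c3)Oc12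
A4 | alternative 2 | 4-{1-[5-(benzyloxy)-3-methoxy-2-(methoxymethoxy)phenoxy]prop-2-yn-1-yl}-1,2-bis(benzyloxy)benzene (racemic) | COCOc1c(OC)cc(OCc2ccccc2)cc1OC(C#C)c1ccc(OCc2ccccc2)c(OCc2ccccc2)c1
A5 | alternative 3 | 2-[3,4-bis(benzyloxy)phenyl]-5,7-dimethoxy-4H-chromen-4-one | COc1cc(OC)c2c(=O)cc(-c3ccc(OCc4ccccc4)c(OCc4ccccc4)c3)oc2c1
A6 | alternative 3 | 3-[3,4-bis(benzyloxy)phenyl]prop-2-ynoic acid | OC(=O)C#Cc1ccc(OCc2ccccc2)c(OCc2ccccc2)c1
A7 | alternative 3 | 3,5-dimethoxy-2-(trimethylsilyl)phenyl trifluoromethanesulfonate | COc1cc(OC)c([Si](C)(C)C)c(OS(=O)(=O)C(F)(F)F)c1
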